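## The problem

Compound 25 is a 2-aryl-3-(hydroxymethyl)-2,3-dihydrobenzofuran: a five-membered ring O1–C2–C3–C3a–C7a fused to a benzene ring that carries a methoxy group at C7 and a three-carbon chain at C5, the chain ending in an (E)-ferulate ester. The two stereocentres are adjacent, C2 (R, bearing the guaiacyl ring) and C3 (S, bearing the C9 hydroxymethyl group), with the aryl and hydroxymethyl groups trans. C2 is a p-oxybenzylic ether carbon that can ionise, so it can in principle be corrected thermodynamically from C3, since trans is the more stable arrangement. C3 cannot be repaired once C9 is an alcohol and has to be set absolutely by a reagent or catalyst. The cinnamate ester does not tolerate hydroxide, hydrogenation or alkene-cleaving oxidants, the two free guaiacol-type phenols do not tolerate oxidants such as periodate, and the C2–O1 benzylic aryl ether is at risk from strong acid, hydrogenolysis and phenoxide-driven quinone methide opening. Of three hydroxyl-bearing positions plus the ferulate phenol, exactly one aliphatic oxygen must carry the acyl group, so the order of events at the chain terminus decides how many protecting groups are needed. The enabling feature is that C2 and C3 are the two carbons of the C2=C3 bond of a benzofuran and need an aryl group and a one-carbon arm on opposite faces. That is the outcome of an anti addition across this bond, and a tetracoordinate boron on C2 makes C3 nucleophilic and hands its aryl group to C2 as C3 is alkylated.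

## Retrosynthesis

**Ester (25 ⇐ 24 ⇐ 21 + 22).** After removal of one phenolic methoxymethyl (MOM) group (25 from 24), the ester is cut at its alkyl C–O bond, between the carboxylate oxygen and the chain CH2, not at the acyl C–O bond. Acylation of a chain alcohol would have to distinguish it from the C9 alcohol and from two phenols and would cost several protecting-group steps. Alkylation of the ferulate anion of 22 by a primary halide distinguishes the sites by acidity alone, because hydrogen carbonate ionises only the carboxylic acid. The precursor 21 therefore carries the chain terminus as a chloride and the C9 alcohol free. The forward reaction must be a clean SN2 displacement with iodide assistance, and the chloride must survive organolithium reagents at −78 °C, Pd(0), fluoride, osmium and borohydride on the way.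

**C9 (21 ⇐ 18 ⇐ 17).** The hydroxymethyl carbon is traced to the inner CH2 of an allyl group: the C9=C10 bond of the propenyl compound 18 is cut, and 18 comes from the allyl compound 17 by moving the double bond one position. A one-carbon electrophile introduced directly would save two steps, but the allyl group is the electrophile for which a chiral catalyst can be expected to control the new C3 centre. The forward steps must stop the isomerisation at the propenyl stage and must not let the intermediate α-aryl aldehyde enolise.

**C2–H (17 ⇐ 16).** The C2–H bond is traced to a C2–B bond. The precursor 16 has a fully substituted C2 bearing boron, the aryl group and O1. The forward reaction must replace boron by hydrogen with retention, so that the aryl group stays trans to the C3 arm.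

**Key disconnection (16 ⇐ 10 + 14 + 13).** The C3–C9 and C2–C1′ bonds are cut together. This returns the flat benzofuran-2-yl boronic ester 10, the aryllithium 14 and allyl acetate 13. Cutting O1–C2 or C3–C3a instead would require an acyclic or ring-expanded precursor in which the stereocentres are built beforehand; here both arise in one step from achiral components. The forward reaction must allylate C3 of the boronate 15 enantioselectively with concurrent anti migration of the aryl group from boron to C2.

**Benzofuran (10 ⇐ 9 ⇐ 8 ⇐ 4 + 5 ⇐ 3 ⇐ 1).** The C2–B bond comes from C–H borylation of 9, the chloride from the alcohol 8, and the furan ring (O1–C2 and C3–C3a) from the iodophenol 4 and trimethylsilylacetylene 5. Iodophenol 4 comes from dihydroconiferyl alcohol 3, and 3 from eugenol 1. Eugenol already contains the benzene ring with the phenol oxygen (O1), the methoxy group (C7) and the three-carbon chain (C5) in the correct positions. Because the phenol is consumed in ring formation before the chain alcohol is converted, no selective protection is needed.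

**Aryl donor (14 ⇐ 12 ⇐ 11).** The aryllithium comes from bromide 12 by halogen–lithium exchange, and 12 from 4-bromo-2-methoxyphenol 11. The phenol is masked as a MOM ether, not a silyl ether, because a silyl ether would be lost to fluoride in the protodeboronation. A free guaiacol would not survive periodate, and the MOM group leaves under dilute acid, which the cinnamate tolerates.

## Roads not taken

Alternative 1: De novo construction of the benzene ring by [2+2+2] cyclotrimerisation. The cut is through C3a–C7a, C4–C5 and C6–C7. A ruthenium or rhodium catalyst would join the silyl ynol ether diyne A2 with the pentynyl silyl ether A3 to give the 7-triethylsilyl dihydrobenzofuran A1, closing the dihydrofuran and benzene rings together.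
- Merits: three C–C bonds and two rings form in one step, and both stereocentres would be fixed beforehand by established acyclic methods, so the key step would not have to deliver any stereoselectivity. In that respect it is safer than step 7 of the chosen plan.
- Weak points: A2 is a secondary benzylic ynol ether with two stereocentres and needs its own multistep asymmetric synthesis. Such ethers are thermally fragile. The unsymmetrical alkyne A3 can insert in two orientations (chain at C5 or C6). The silyl group at C7 of A1 still has to be turned into a methoxy group, which for a trialkylsilyl arene takes several steps.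
- Comparison: the chosen plan takes the whole arene with all three substituents from eugenol and needs no correction at C7. What it has to set against the safer stereochemistry of this road is an unproven catalytic step.

Alternative 2: Wolff ring contraction. The cut is C3–C3a. Photolysis of the 3-diazochroman-4-one A4 in methanol would expel nitrogen, shift the aryl carbon from the carbonyl carbon to C3 and trap the ketene as the methyl ester A5, which is equilibrated to trans.
- Merits: chromanones are easy to assemble, and C9 arrives as an ester, one reduction away from the hydroxymethyl group. This is better than the chosen plan, which spends steps 9 and 10 trimming an allyl group. The trans relationship is also obtained by simple base equilibration at C3.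
- Weak points: the C2 centre of a 2-arylchromanone is labile to retro-oxa-Michael opening under the basic diazo-transfer conditions. The carbene from A4 has a C2–H bond next to it, so a 1,2-hydride shift to the aromatic flavone competes with ring contraction. The benzyl ether in A5 would have to be removed by hydrogenolysis before the cinnamate is introduced, which adds protecting-group steps.
- Comparison: the chosen plan sets both centres with one catalyst and keeps C2 non-epimerisable until the end, at the price of two extra steps to reach C9.

Alternative 3: Quinone methide ring closure. The cut is O1–C2. Mild acid would ionise the p-hydroxybenzylic alcohol of the acyclic triol A6 to a p-quinone methide, and the ortho phenol adds to C2 to give A7 with the ring closed trans.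
- Merits: this is the best-precedented road to this class, and in reliability it is better than the chosen plan. The C3 centre comes from an auxiliary-controlled aldol reaction, the closure corrects itself towards trans, and C9 is at the right oxidation level throughout.
- Weak points: it needs a stoichiometric auxiliary and an ortho-oxygenated arylacetic acid that takes several steps from eugenol-type material. A7 emerges with a free phenol, a free C9 alcohol and a protected chain alcohol, so a conventional acylation end-game would need further protection and deprotection.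
- Comparison: the chosen plan offers catalytic creation of both centres in one step from flat precursors and a shorter sequence. Its known-chemistry fallback for step 7 is deliberately placed in equally well-precedented territory.

Key step: step 7

Assumption: step 7 is written for the enantiomer of H8-BINAP that gives the 3R centre of 16. The sense of induction for a benzofuran-2-yl boronate cannot be predicted with certainty.

## Route

Step 1
Reactants: 1 eugenol (4-allyl-2-methoxyphenol)
Product: 3 4-(3-hydroxypropyl)-2-methoxyphenol (dihydroconiferyl alcohol), via alkylborane 2 (not isolated)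
Conditions: 9-BBN (2.2 equiv), THF, 0 °C → rt; then 3 M NaOH, 30% H2O2, 0 °C → rt
Reagents that add atoms: hydrogen peroxide, OO
Why: Brown hydroboration–oxidation: the bulky dialkylborane places boron on the terminal carbon of the allyl group and alkaline peroxide replaces boron by hydroxyl; the second equivalent of 9-BBN allows for the acidic phenol, which is returned on work-up.

Step 2
Reactants: 3 4-(3-hydroxypropyl)-2-methoxyphenol
Product: 4 4-(3-hydroxypropyl)-2-iodo-6-methoxyphenol
Conditions: NaI (1.05 equiv), NaOH (1.05 equiv), aq. NaOCl (1.05 equiv, dropwise), MeOH, 0 °C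
Reagents that add atoms: sodium iodide, [Na+].[I-]
Why: Electrophilic aromatic iodination of the phenolate by hypoiodite generated in situ; the para position is blocked by the chain and one ortho position by the methoxy group, so iodine enters C6, the only free position ortho to the phenolate oxygen.

Step 3
Reactants: 4 4-(3-hydroxypropyl)-2-iodo-6-methoxyphenol; 5 ethynyl(trimethyl)silane
Product: 8 3-(7-methoxy-1-benzofuran-5-yl)propan-1-ol, via silylalkynylphenol 6 (not isolated), via ethynylphenol 7 (not isolated)
Conditions: PdCl2(PPh3)2 (2 mol%), CuI (4 mol%), 5 (1.3 equiv), Et3N, THF, rt; then TBAF (1 M in THF, 2.2 equiv), 60 °C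
Reagents that add atoms: none
Why: Sonogashira coupling at the aryl iodide, then in the same flask fluoride desilylation of the alkyne and 5-endo-dig addition of the phenolate to the terminal alkyne (assisted by the copper salt still present), which builds the furan ring with C2 unsubstituted; the primary alcohol is a spectator.

Step 4
Reactants: 8 3-(7-methoxy-1-benzofuran-5-yl)propan-1-ol
Product: 9 5-(3-chloropropyl)-7-methoxy-1-benzofuran
Conditions: PPh3 (1.3 equiv), CCl4 (3 equiv), CH2Cl2, 0 → 40 °C
Reagents that add atoms: carbon tetrachloride, ClC(Cl)(Cl)Cl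
Why: Appel reaction: the alcohol is activated as an alkoxyphosphonium ion and displaced by chloride (SN2) under neutral conditions that leave the electron-rich benzofuran alone; the chloride is the masked leaving group for the final ester formation.

Step 5
Reactants: 9 5-(3-chloropropyl)-7-methoxy-1-benzofuran
Product: 10 2-[5-(3-chloropropyl)-7-methoxy-1-benzofuran-2-yl]-4,4,5,5-tetramethyl-1,3,2-dioxaborolane
Conditions: [Ir(OMe)(cod)]2 (1.5 mol%), dtbpy (3 mol%), B2pin2 (1.0 equiv), THF, 50 °C
Reagents that add atoms: bis(pinacolato)diboron, CC1(C)OB(OC1(C)C)B1OC(C)(C)C(C)(C)O1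
Why: Iridium-catalysed aromatic C–H borylation: benzofurans react at C2, the C–H bond next to the ring oxygen, and the benzenoid C4–H and C6–H bonds are each flanked by substituents; the alkyl chloride and the methyl ether are tolerated.

Step 6
Reactants: 11 4-bromo-2-methoxyphenol
Product: 12 4-bromo-2-methoxy-1-(methoxymethoxy)benzene
Conditions: MOMCl (1.3 equiv), i-Pr2NEt (1.5 equiv), CH2Cl2, 0 °C → rt
Reagents that add atoms: chloromethyl methyl ether, COCCl
Why: O-Alkylation of the phenol to the methoxymethyl acetal; this group withstands tert-butyllithium at −78 °C, fluoride, osmium/periodate and borohydride and leaves under dilute acid at the end.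

Step 7
Reactants: 12 4-bromo-2-methoxy-1-(methoxymethoxy)benzene; 10 2-[5-(3-chloropropyl)-7-methoxy-1-benzofuran-2-yl]-4,4,5,5-tetramethyl-1,3,2-dioxaborolane; 13 allyl acetate
Product: 16 2-[(2R,3R)-3-allyl-5-(3-chloropropyl)-7-methoxy-2-[3-methoxy-4-(methoxymethoxy)phenyl]-2,3-dihydro-1-benzofuran-2-yl]-4,4,5,5-tetramethyl-1,3,2-dioxaborolane (aryl trans to allyl; boron cis to allyl), via aryllithium 14 (not isolated), via lithium boronate complex 15 (not isolated)
Conditions: 12 (1.1 equiv), t-BuLi (2.1 equiv), THF/Et2O, −78 °C; 10 (1.0 equiv), THF, −78 → 0 °C; then Pd2(dba)3 (2.5 mol%), H8-BINAP (6 mol%, whichever enantiomer leads to (2R,3R)-16), 13 (1.5 equiv), THF, 0 °C → rt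
Reagents that add atoms: none
Why: Proposed new method: aryllithium 14 adds to the empty boron orbital of 10 to give the tetracoordinate boronate 15, whose C2=C3 bond is an electron-rich π-nucleophile; C3 attacks a terminus of the cationic (π-allyl)palladium–bisphosphine complex formed from 13 on the face away from the metal while the aryl group migrates from boron to C2 antiperiplanar to the forming C3–C9 bond, and acetate leaves as its lithium salt. The closest known reaction type is the palladium-catalysed enantioselective three-component allylation of indol-2-yl boronate complexes with a dearomatising 1,2-metalate shift; the benzofuran case is new because the ring oxygen makes C3 less nucleophilic than in an N-alkylindole and because the C2–O1 bond can act as a leaving group. No ring is closed: the furan ring is only dearomatised and the benzene ring stays intact. C3 is set by the chiral bisphosphine on the π-allyl palladium, which selects one enantiotopic face of the planar boronate in an outer-sphere attack. C2 is set relative to C3 by the stereospecific anti migration, so the aryl group ends trans to the allyl group and boron cis to it, which is the (2R,3R) arrangement. The step needs C3 allylation to outrun transfer of an aryl group from 15 to palladium (allyl–aryl coupling) and ring-opening migration with loss of the C7a phenoxide; the low temperature, the non-transferable pinacol ligand and the strongly electrophilic cationic π-allyl complex are relied on for this, and an aryl group migrates far more readily than a pinacol oxygen.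

Step 8
Reactants: 16 2-[(2R,3R)-3-allyl-5-(3-chloropropyl)-7-methoxy-2-[3-methoxy-4-(methoxymethoxy)phenyl]-2,3-dihydro-1-benzofuran-2-yl]-4,4,5,5-tetramethyl-1,3,2-dioxaborolane
Product: 17 (2R,3R)-3-allyl-5-(3-chloropropyl)-7-methoxy-2-[3-methoxy-4-(methoxymethoxy)phenyl]-2,3-dihydro-1-benzofuran (trans)
Conditions: TBAF·3H2O (3 equiv), toluene, 45 °C
Reagents that add atoms: none
Why: Fluoride-promoted protodeboronation of a tertiary benzylic boronic ester: fluoride forms the boronate and water protonates C2 on the face of the departing boron (retention), so the aryl group stays trans to the allyl group; the MOM ether and the primary chloride are not attacked under these conditions, which is why no silyl ether is carried at this stage.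

Step 9
Reactants: 17 (2R,3R)-3-allyl-5-(3-chloropropyl)-7-methoxy-2-[3-methoxy-4-(methoxymethoxy)phenyl]-2,3-dihydro-1-benzofuran
Product: 18 (2R,3R)-5-(3-chloropropyl)-7-methoxy-2-[3-methoxy-4-(methoxymethoxy)phenyl]-3-[(E)-prop-1-en-1-yl]-2,3-dihydro-1-benzofuran
Conditions: [Ir(cod)(PMePh2)2]PF6 (3 mol%, activated with H2 then purged with N2), THF, rt
Reagents that add atoms: none
Why: Metal-hydride alkene isomerisation (insertion/β-hydride elimination) moves the terminal double bond one position to the (E)-propenyl group; the cationic iridium hydride discriminates strongly against the resulting 1,2-disubstituted alkene, which protects the C3–H bond from a second migration.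

Step 10
Reactants: 18 (2R,3R)-5-(3-chloropropyl)-7-methoxy-2-[3-methoxy-4-(methoxymethoxy)phenyl]-3-[(E)-prop-1-en-1-yl]-2,3-dihydro-1-benzofuran
Product: 21 [(2R,3S)-5-(3-chloropropyl)-7-methoxy-2-[3-methoxy-4-(methoxymethoxy)phenyl]-2,3-dihydro-1-benzofuran-3-yl]methanol, via vicinal diol 19 (not isolated), via aldehyde 20 (not isolated)
Conditions: OsO4 (2 mol%), NaIO4 (4 equiv), 2,6-lutidine (2 equiv), dioxane/H2O 3:1, rt; extractive work-up; NaBH4, MeOH/THF, 0 °C
Reagents that add atoms: osmium tetroxide, O=[Os](=O)(=O)=O (catalytic oxygen carrier, reoxidised by sodium periodate, [Na+].[O-]I(=O)(=O)=O)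
Why: Lemieux–Johnson oxidation (catalytic dihydroxylation and periodate glycol cleavage, buffered by 2,6-lutidine) cuts the propenyl group at C9, and the α-aryl aldehyde 20 is reduced at once with borohydride so that it has no time to enolise; C3 keeps its geometry and is now designated S only because the substituent priorities change.

Step 11
Reactants: 21 [(2R,3S)-5-(3-chloropropyl)-7-methoxy-2-[3-methoxy-4-(methoxymethoxy)phenyl]-2,3-dihydro-1-benzofuran-3-yl]methanol; 22 (E)-ferulic acid
Product: 24 3-[(2R,3S)-3-(hydroxymethyl)-7-methoxy-2-[3-methoxy-4-(methoxymethoxy)phenyl]-2,3-dihydro-1-benzofuran-5-yl]propyl (2E)-3-(4-hydroxy-3-methoxyphenyl)prop-2-enoate, via primary iodide 23 (not isolated)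
Conditions: 22 (1.5 equiv), KHCO3 (1.5 equiv), NaI (1.5 equiv), DMF, 60 °C
Reagents that add atoms: none
Why: O-Alkylation of a carboxylate by a primary halide (SN2) with in situ Finkelstein activation: hydrogen carbonate ionises only the carboxylic acid of 22, not its phenol nor the alcohol of 21, so the ester forms at the chain terminus without protection of the C9 alcohol or of the ferulate phenol.

Step 12
Reactants: 24 3-[(2R,3S)-3-(hydroxymethyl)-7-methoxy-2-[3-methoxy-4-(methoxymethoxy)phenyl]-2,3-dihydro-1-benzofuran-5-yl]propyl (2E)-3-(4-hydroxy-3-methoxyphenyl)prop-2-enoate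
Product: 25 3-[(2R,3S)-2-(4-hydroxy-3-methoxyphenyl)-3-(hydroxymethyl)-7-methoxy-2,3-dihydro-1-benzofuran-5-yl]propyl (2E)-3-(4-hydroxy-3-methoxyphenyl)prop-2-enoate (CNP0149450.1)
Conditions: 2 M aq. HCl, THF/i-PrOH, 40 °C
Reagents that add atoms: none
Why: Acid-catalysed hydrolysis of the aryl methoxymethyl acetal; the cinnamate ester and the primary alcohol are stable to dilute aqueous acid at this temperature, and any reversible ionisation of the C2–O1 bond recloses to the more stable trans isomer because C3 is fixed.

## Compound list

1 | eugenol (4-allyl-2-methoxyphenol) | C=CCc1ccc(O)c(OC)c1 | starting material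
2 | 9-[3-(4-hydroxy-3-methoxyphenyl)propyl]-9-borabicyclo[3.3.1]nonane (phenol shown free) | COc1cc(CCCB2C3CCCC2CCC3)ccc1O | intermediate (not isolated)
3 | 4-(3-hydroxypropyl)-2-methoxyphenol | OCCCc1ccc(O)c(OC)c1 | intermediate
4 | 4-(3-hydroxypropyl)-2-iodo-6-methoxyphenol | OCCCc1cc(I)c(O)c(OC)c1 | intermediate
5 | ethynyl(trimethyl)silane | C#C[Si](C)(C)C | starting material
6 | 4-(3-hydroxypropyl)-2-methoxy-6-[(trimethylsilyl)ethynyl]phenol | OCCCc1cc(C#C[Si](C)(C)C)c(O)c(OC)c1 | intermediate (not isolated)
7 | 2-ethynyl-4-(3-hydroxypropyl)-6-methoxyphenol | OCCCc1cc(C#C)c(O)c(OC)c1 | intermediate (not isolated)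
8 | 3-(7-methoxy-1-benzofuran-5-yl)propan-1-ol | OCCCc1cc(OC)c2occc2c1 | intermediate
9 | 5-(3-chloropropyl)-7-methoxy-1-benzofuran | ClCCCc1cc(OC)c2occc2c1 | intermediate
10 | 2-[5-(3-chloropropyl)-7-methoxy-1-benzofuran-2-yl]-4,4,5,5-tetramethyl-1,3,2-dioxaborolane | ClCCCc1cc(OC)c2oc(B3OC(C)(C)C(C)(C)O3)cc2c1 | intermediate
11 | 4-bromo-2-methoxyphenol | COc1cc(Br)ccc1O | starting material
12 | 4-bromo-2-methoxy-1-(methoxymethoxy)benzene | COCOc1ccc(Br)cc1OC | intermediate
13 | allyl acetate | C=CCOC(C)=O | starting material
14 | [3-methoxy-4-(methoxymethoxy)phenyl]lithium | COCOc1ccc([Li])cc1OC | intermediate (not isolated)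
15 | lithium [5-(3-chloropropyl)-7-methoxy-1-benzofuran-2-yl][3-methoxy-4-(methoxymethoxy)phenyl](2,3-dimethylbutane-2,3-diolato)borate | [Li+].ClCCCc1cc(OC)c2oc(cc2c1)[B-]3(OC(C)(C)C(C)(C)O3)c4ccc(OCOC)c(OC)c4 | intermediate (not isolated)
16 | 2-[(2R,3R)-3-allyl-5-(3-chloropropyl)-7-methoxy-2-[3-methoxy-4-(methoxymethoxy)phenyl]-2,3-dihydro-1-benzofuran-2-yl]-4,4,5,5-tetramethyl-1,3,2-dioxaborolane | ClCCCc1cc(OC)c2c(c1)[C@@H](CC=C)[C@](B3OC(C)(C)C(C)(C)O3)(c4ccc(OCOC)c(OC)c4)O2 | intermediate
17 | (2R,3R)-3-allyl-5-(3-chloropropyl)-7-methoxy-2-[3-methoxy-4-(methoxymethoxy)phenyl]-2,3-dihydro-1-benzofuran | ClCCCc1cc(OC)c2c(c1)[C@@H](CC=C)[C@H](c3ccc(OCOC)c(OC)c3)O2 | intermediate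
18 | (2R,3R)-5-(3-chloropropyl)-7-methoxy-2-[3-methoxy-4-(methoxymethoxy)phenyl]-3-[(E)-prop-1-en-1-yl]-2,3-dihydro-1-benzofuran | ClCCCc1cc(OC)c2c(c1)[C@@H](/C=C/C)[C@H](c3ccc(OCOC)c(OC)c3)O2 | intermediate
19 | 1-[(2R,3S)-5-(3-chloropropyl)-7-methoxy-2-[3-methoxy-4-(methoxymethoxy)phenyl]-2,3-dihydro-1-benzofuran-3-yl]propane-1,2-diol (mixture at the two carbinol carbons) | ClCCCc1cc(OC)c2c(c1)[C@@H](C(O)C(C)O)[C@H](c3ccc(OCOC)c(OC)c3)O2 | intermediate (not isolated)
20 | (2R,3R)-5-(3-chloropropyl)-7-methoxy-2-[3-methoxy-4-(methoxymethoxy)phenyl]-2,3-dihydro-1-benzofuran-3-carbaldehyde | ClCCCc1cc(OC)c2c(c1)[C@@H](C=O)[C@H](c3ccc(OCOC)c(OC)c3)O2 | intermediate (not isolated)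
21 | [(2R,3S)-5-(3-chloropropyl)-7-methoxy-2-[3-methoxy-4-(methoxymethoxy)phenyl]-2,3-dihydro-1-benzofuran-3-yl]methanol | ClCCCc1cc(OC)c2c(c1)[C@@H](CO)[C@H](c3ccc(OCOC)c(OC)c3)O2 | intermediate
22 | (E)-ferulic acid | COc1cc(/C=C/C(=O)O)ccc1O | starting material
23 | [(2R,3S)-5-(3-iodopropyl)-7-methoxy-2-[3-methoxy-4-(methoxymethoxy)phenyl]-2,3-dihydro-1-benzofuran-3-yl]methanol | ICCCc1cc(OC)c2c(c1)[C@@H](CO)[C@H](c3ccc(OCOC)c(OC)c3)O2 | intermediate (not isolated)
24 | 3-[(2R,3S)-3-(hydroxymethyl)-7-methoxy-2-[3-methoxy-4-(methoxymethoxy)phenyl]-2,3-dihydro-1-benzofuran-5-yl]propyl (2E)-3-(4-hydroxy-3-methoxyphenyl)prop-2-enoate | COc1cc(/C=C/C(=O)OCCCc2cc(OC)c3c(c2)[C@@H](CO)[C@H](c2ccc(OCOC)c(OC)c2)O3)ccc1O | intermediate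
25 | 3-[(2R,3S)-2-(4-hydroxy-3-methoxyphenyl)-3-(hydroxymethyl)-7-methoxy-2,3-dihydro-1-benzofuran-5-yl]propyl (2E)-3-(4-hydroxy-3-methoxyphenyl)prop-2-enoate | COc1cc(/C=C/C(=O)OCCCc2cc(OC)c3c(c2)[C@@H](CO)[C@H](c2ccc(O)c(OC)c2)O3)ccc1O | target

## Step count and risk

Total: 12 steps. Longest linear sequence: 11 steps (eugenol 1 to 25 through steps 1–5 and 7–12); step 6 is a one-step branch.

**Step 7 (key step, proposed new method).** The boronate 15 is most likely to be diverted before C3 is allylated. An aryl group can be transferred from boron to palladium and coupled with the allyl fragment, or the 1,2-shift can take place with opening of the ring and departure of the C7a phenoxide. Both become competitive because the benzofuran π-system is a weaker nucleophile than the indole one. Insufficient facial selectivity at C3 is the second concern.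

Fallback with known chemistry, from 10 to 21:
- Oxidation of the C–B bond of 10 (NaBO3·4H2O, THF/H2O) should give the lactone 5-(3-chloropropyl)-7-methoxy-1-benzofuran-2(3H)-one F1, and methanolysis (K2CO3, MeOH) opens it to methyl 2-[5-(3-chloropropyl)-2-hydroxy-3-methoxyphenyl]acetate F2.
- Aryllithium 14 is quenched with DMF to 3-methoxy-4-(methoxymethoxy)benzaldehyde F3, which is reduced (NaBH4) to [3-methoxy-4-(methoxymethoxy)phenyl]methanol F4.
- Mitsunobu etherification of the phenol F2 with F4 gives methyl 2-[5-(3-chloropropyl)-3-methoxy-2-{[3-methoxy-4-(methoxymethoxy)phenyl]methoxy}phenyl]acetate F5, and diazo transfer (p-ABSA, DBU) gives the aryldiazoacetate F6.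
- A chiral dirhodium(II) carboxylate then effects intramolecular carbenoid insertion into the benzylic ether C–H bond, closing the ring to the cis ester methyl (2R,3S)-5-(3-chloropropyl)-7-methoxy-2-[3-methoxy-4-(methoxymethoxy)phenyl]-2,3-dihydro-1-benzofuran-3-carboxylate F7.
- Sodium methoxide epimerises C3 to the trans ester methyl (2R,3R)-5-(3-chloropropyl)-7-methoxy-2-[3-methoxy-4-(methoxymethoxy)phenyl]-2,3-dihydro-1-benzofuran-3-carboxylate F8, and LiBH4 reduces it to 21, where the route is rejoined.

**Step 8.** The likely failure is loss of configuration at C2 through a free benzylic carbanion, or sluggish protonolysis. The electron-rich aryl group disfavours build-up of negative charge at C2, and a tertiary boronic ester with an oxygen on the same carbon is thinly supported for the fluoride protocol. Slow attack of fluoride on the primary chloride at long reaction times is a further concern.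

Fallback, from 16 to 17, giving up stereospecific replacement for thermodynamic control at C2 from C3:
- Phenyllithium converts 16 into the lithium phenylboronate complex F9. Single-electron oxidation under photoredox conditions with a thiol as hydrogen-atom donor cleaves the C–B bond through the C2 radical and gives 17 mixed with its C2 epimer (2S,3R)-3-allyl-5-(3-chloropropyl)-7-methoxy-2-[3-methoxy-4-(methoxymethoxy)phenyl]-2,3-dihydro-1-benzofuran F10.
- Trifluoroacetic acid in CH2Cl2 equilibrates C2 through the p-alkoxybenzylic cation towards the trans isomer and at the same time removes the acetal, giving 4-[(2R,3R)-3-allyl-5-(3-chloropropyl)-7-methoxy-2,3-dihydro-1-benzofuran-2-yl]-2-methoxyphenol F11.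
- MOMCl/i-Pr2NEt returns 17.

**Step 9.** The likely failure is migration of the double bond beyond the propenyl stage into C3 and on to the aromatic 3-propylbenzofuran, which would erase both stereocentres. The driving force for this is large once a metal hydride reaches the C3–H bond.

Fallback, from 17 to 21, without any isomerisation:
- Lemieux–Johnson cleavage of the terminal alkene of 17 gives 2-[(2R,3R)-5-(3-chloropropyl)-7-methoxy-2-[3-methoxy-4-(methoxymethoxy)phenyl]-2,3-dihydro-1-benzofuran-3-yl]acetaldehyde F12.
- TBSOTf/Et3N converts it into the silyl enol ether tert-butyl({2-[(2R,3R)-5-(3-chloropropyl)-7-methoxy-2-[3-methoxy-4-(methoxymethoxy)phenyl]-2,3-dihydro-1-benzofuran-3-yl]ethenyl}oxy)dimethylsilane F13.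
- Ozonolysis of this very electron-rich alkene at −78 °C with borohydride work-up removes the second carbon and gives 21 through aldehyde 20.

**Step 10.** The likely failure is enolisation of the α-aryl aldehyde 20 during the buffered periodate stage and work-up. This leads to epimerisation at C3 or to β-elimination of the C7a phenoxide, with ring opening and loss of both centres on reclosure.

Fallback, from 18 to 21: ozonolysis of 18 in CH2Cl2 at −78 °C to an indicator end-point gives the ozonide (2R,3R)-5-(3-chloropropyl)-7-methoxy-2-[3-methoxy-4-(methoxymethoxy)phenyl]-3-(5-methyl-1,2,4-trioxolan-3-yl)-2,3-dihydro-1-benzofuran F14. This is reduced in the cold by NaBH4/MeOH directly to 21, so the aldehyde never accumulates in a basic aqueous medium.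

**Step 12.** The likely failure is acid-induced ionisation of the C2–O1 bond once the phenol is free, with trapping by solvent. Attack of the released formaldehyde on the electron-rich rings and slow solvolysis of the cinnamate ester during a prolonged deprotection are further concerns.

Fallback, from 21 to 25, reversing the order of the last two operations:
- The acetal of 21 is hydrolysed first, when no ester is present and the conditions can be chosen freely, to give 4-[(2R,3S)-5-(3-chloropropyl)-3-(hydroxymethyl)-7-methoxy-2,3-dihydro-1-benzofuran-2-yl]-2-methoxyphenol F15.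
- The union with 22 under the conditions of step 11 (KHCO3, NaI, DMF), through the iodide 4-[(2R,3S)-3-(hydroxymethyl)-5-(3-iodopropyl)-7-methoxy-2,3-dihydro-1-benzofuran-2-yl]-2-methoxyphenol F16, then gives 25 directly as the last step. Selectivity for the carboxylate over both phenols rests on the same acidity argument.

## Further compounds

F1 | step 7 | 5-(3-chloropropyl)-7-methoxy-1-benzofuran-2(3H)-one | ClCCCc1cc(OC)c2OC(=O)Cc2c1
F2 | step 7 | methyl 2-[5-(3-chloropropyl)-2-hydroxy-3-methoxyphenyl]acetate | ClCCCc1cc(OC)c(O)c(CC(=O)OC)c1
F3 | step 7 | 3-methoxy-4-(methoxymethoxy)benzaldehyde | O=Cc1ccc(OCOC)c(OC)c1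
F4 | step 7 | [3-methoxy-4-(methoxymethoxy)phenyl]methanol | OCc1ccc(OCOC)c(OC)c1
F5 | step 7 | methyl 2-[5-(3-chloropropyl)-3-methoxy-2-{[3-methoxy-4-(methoxymethoxy)phenyl]methoxy}phenyl]acetate | ClCCCc1cc(OC)c(OCc2ccc(OCOC)c(OC)c2)c(CC(=O)OC)c1
F6 | step 7 | methyl 2-[5-(3-chloropropyl)-3-methoxy-2-{[3-methoxy-4-(methoxymethoxy)phenyl]methoxy}phenyl]-2-diazoacetate | ClCCCc1cc(OC)c(OCc2ccc(OCOC)c(OC)c2)c(C(=[N+]=[N-])C(=O)OC)c1
F7 | step 7 | methyl (2R,3S)-5-(3-chloropropyl)-7-methoxy-2-[3-methoxy-4-(methoxymethoxy)phenyl]-2,3-dihydro-1-benzofuran-3-carboxylate (cis) | ClCCCc1cc(OC)c2c(c1)[C@H](C(=O)OC)[C@H](c3ccc(OCOC)c(OC)c3)O2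
F8 | step 7 | methyl (2R,3R)-5-(3-chloropropyl)-7-methoxy-2-[3-methoxy-4-(methoxymethoxy)phenyl]-2,3-dihydro-1-benzofuran-3-carboxylate (trans) | ClCCCc1cc(OC)c2c(c1)[C@@H](C(=O)OC)[C@H](c3ccc(OCOC)c(OC)c3)O2
F9 | step 8 | lithium [(2R,3R)-3-allyl-5-(3-chloropropyl)-7-methoxy-2-[3-methoxy-4-(methoxymethoxy)phenyl]-2,3-dihydro-1-benzofuran-2-yl](phenyl)(2,3-dimethylbutane-2,3-diolato)borate | [Li+].ClCCCc1cc(OC)c2c(c1)[C@@H](CC=C)[C@]([B-]3(c5ccccc5)OC(C)(C)C(C)(C)O3)(c4ccc(OCOC)c(OC)c4)O2
F10 | step 8 | (2S,3R)-3-allyl-5-(3-chloropropyl)-7-methoxy-2-[3-methoxy-4-(methoxymethoxy)phenyl]-2,3-dihydro-1-benzofuran (cis) | ClCCCc1cc(OC)c2c(c1)[C@@H](CC=C)[C@@H](c3ccc(OCOC)c(OC)c3)O2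
F11 | step 8 | 4-[(2R,3R)-3-allyl-5-(3-chloropropyl)-7-methoxy-2,3-dihydro-1-benzofuran-2-yl]-2-methoxyphenol | ClCCCc1cc(OC)c2c(c1)[C@@H](CC=C)[C@H](c3ccc(O)c(OC)c3)O2
F12 | step 9 | 2-[(2R,3R)-5-(3-chloropropyl)-7-methoxy-2-[3-methoxy-4-(methoxymethoxy)phenyl]-2,3-dihydro-1-benzofuran-3-yl]acetaldehyde | ClCCCc1cc(OC)c2c(c1)[C@@H](CC=O)[C@H](c3ccc(OCOC)c(OC)c3)O2
F13 | step 9 | tert-butyl({2-[(2R,3R)-5-(3-chloropropyl)-7-methoxy-2-[3-methoxy-4-(methoxymethoxy)phenyl]-2,3-dihydro-1-benzofuran-3-yl]ethenyl}oxy)dimethylsilane (E/Z mixture) | ClCCCc1cc(OC)c2c(c1)[C@@H](C=CO[Si](C)(C)C(C)(C)C)[C@H](c3ccc(OCOC)c(OC)c3)O2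
F14 | step 10 | (2R,3R)-5-(3-chloropropyl)-7-methoxy-2-[3-methoxy-4-(methoxymethoxy)phenyl]-3-(5-methyl-1,2,4-trioxolan-3-yl)-2,3-dihydro-1-benzofuran | ClCCCc1cc(OC)c2c(c1)[C@@H](C3OOC(C)O3)[C@H](c4ccc(OCOC)c(OC)c4)O2
F15 | step 12 | 4-[(2R,3S)-5-(3-chloropropyl)-3-(hydroxymethyl)-7-methoxy-2,3-dihydro-1-benzofuran-2-yl]-2-methoxyphenol | ClCCCc1cc(OC)c2c(c1)[C@@H](CO)[C@H](c3ccc(O)c(OC)c3)O2
F16 | step 12 | 4-[(2R,3S)-3-(hydroxymethyl)-5-(3-iodopropyl)-7-methoxy-2,3-dihydro-1-benzofuran-2-yl]-2-methoxyphenol | ICCCc1cc(OC)c2c(c1)[C@@H](CO)[C@H](c3ccc(O)c(OC)c3)O2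
A1 | alternative 1 | (2R,3S)-trans-5-[3-(tert-butyldimethylsilyloxy)propyl]-2-[3-methoxy-4-(methoxymethoxy)phenyl]-7-(triethylsilyl)-3-[(triisopropylsilyloxy)methyl]-2,3-dihydro-1-benzofuran | CC(C)(C)[Si](C)(C)OCCCc2cc([Si](CC)(CC)CC)c3c(c2)[C@@H](CO[Si](C(C)C)(C(C)C)C(C)C)[C@H](c2ccc(OCOC)c(OC)c2)O3
A2 | alternative 1 | silyl ynol ether diyne: 1-[3-methoxy-4-(methoxymethoxy)phenyl]-2-[(triisopropylsilyloxy)methyl]but-3-yn-1-yl (triethylsilyl)ethynyl ether, stereocentres as in A1 | C#C[C@@H](CO[Si](C(C)C)(C(C)C)C(C)C)[C@H](c1ccc(OCOC)c(OC)c1)OC#C[Si](CC)(CC)CC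
A3 | alternative 1 | tert-butyl(dimethyl)(pent-4-yn-1-yloxy)silane | C#CCCCO[Si](C)(C)C(C)(C)C
A4 | alternative 2 | (2S)-2-(4-benzyloxy-3-methoxyphenyl)-6-[3-(tert-butyldimethylsilyloxy)propyl]-3-diazo-8-methoxychroman-4-one | CC(C)(C)[Si](C)(C)OCCCc1cc(OC)c2O[C@@H](c3ccc(OCc4ccccc4)c(OC)c3)C(=[N+]=[N-])C(=O)c2c1
A5 | alternative 2 | methyl (2R,3R)-trans-2-(4-benzyloxy-3-methoxyphenyl)-5-[3-(tert-butyldimethylsilyloxy)propyl]-7-methoxy-2,3-dihydro-1-benzofuran-3-carboxylate | CC(C)(C)[Si](C)(C)OCCCc2cc(OC)c3c(c2)[C@@H](C(=O)OC)[C@H](c2ccc(OCc4ccccc4)c(OC)c2)O3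
A6 | alternative 3 | 2-{5-[3-(tert-butyldimethylsilyloxy)propyl]-2-hydroxy-3-methoxyphenyl}-1-(4-hydroxy-3-methoxyphenyl)propane-1,3-diol, configured at C2 as the future C3 of A7, carbinol carbon of either configuration | CC(C)(C)[Si](C)(C)OCCCc1cc(OC)c(O)c(c1)[C@@H](CO)C(O)c1ccc(O)c(OC)c1
A7 | alternative 3 | 4-[(2R,3S)-5-[3-(tert-butyldimethylsilyloxy)propyl]-3-(hydroxymethyl)-7-methoxy-2,3-dihydro-1-benzofuran-2-yl]-2-methoxyphenol | CC(C)(C)[Si](C)(C)OCCCc2cc(OC)c3c(c2)[C@@H](CO)[C@H](c2ccc(O)c(OC)c2)O3
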